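A substrate curve gone flat looks like a finished flask, but what was made can go on sinking after the substrate stops, so follow the fraction left of what was made.

| setting | amber | teal | green | epsilon | gamma | alpha |
|---|---|---|---|---|---|---|
| substrate | 1 mM | 1 mM | 1.5 mM | 1.0 mM | 1.0 mM | 1.0 mM |
| partner | 0.47 equiv | 1 equiv | 0.70 equiv | 0.700 equiv | 0.700 equiv | 0.700 equiv |
| temperature | 55 °C | 85 °C | 55 °C | 60 °C | 85 °C | 110 °C |
| remark | run made earlier | run made earlier | run made earlier |  |  |  |
| time |  |  |  | 4.0 min | 4.0 min | 4.0 min |

amber run (percent of the substrate charged)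

| time / min | side product / % | isomer of the product / % | substrate / % | target / % | intermediate / % |
|---|---|---|---|---|---|
| 0.250 | 0.4 | 1.5 | 79.5 | 2.8 | 16.5 |
| 0.667 | 2.8 | 3.8 | 64.8 | 11.9 | 16.8 |
| 1.33 | 5.6 | 7.8 | 57.4 | 21.6 | 8.6 |
| 2.00 | 5.1 | 8.8 | 54.3 | 26.2 | 5.4 |
| 3.00 | 6.1 | 8.3 | 53.9 | 27.9 | 2.4 |
| 4.00 | 6.7 | 9.1 | 52.7 | 28.7 | 3.1 |
| 5.00 | 7.5 | 7.6 | 52.9 | 27.8 | 2.9 |

teal run (percent of the substrate charged)

| time / s | side product / % | isomer of the product / % | substrate / % | target / % | intermediate / % |
|---|---|---|---|---|---|
| 10.0 | 8.1 | 9.5 | 31.3 | 44.5 | 8.4 |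
| 12.0 | 7.8 | 9.7 | 27.5 | 48.3 | 6.7 |
| 15.0 | 8.5 | 9.2 | 23.0 | 52.2 | 6.3 |
| 25.0 | 12.3 | 7.3 | 15.3 | 61.6 | 3.9 |
| 40.0 | 13.9 | 5.2 | 10.3 | 66.3 | 2.6 |
| 50.0 | 15.9 | 5.1 | 8.6 | 68.7 | 3.1 |
| 80.0 | 19.8 | 3.5 | 6.3 | 67.8 | 2.0 |

green run (percent of the substrate charged)

| time / min | side product / % | isomer of the product / % | substrate / % | target / % | intermediate / % |
|---|---|---|---|---|---|
| 0.417 | 1.8 | 4.7 | 52.6 | 11.2 | 28.6 |
| 1.33 | 6.1 | 11.9 | 36.1 | 34.0 | 13.7 |
| 2.00 | 7.9 | 12.0 | 32.0 | 38.9 | 8.1 |
| 3.00 | 9.2 | 13.2 | 30.3 | 42.3 | 4.3 |
| 5.00 | 11.3 | 11.7 | 31.0 | 43.3 | 2.7 |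

(readings scatter by 0.5 percentage points)

* which of these there is most of at the end, counted by the substrate in it, epsilon (target / isomer of the product / intermediate / side product / substrate)
* which of these there is most of at the end, counted by the substrate in it, gamma (target / isomer of the product / intermediate / side product / substrate)
* which of these there is most of at the end, counted by the substrate in it, alpha (target / isomer of the product / intermediate / side product / substrate)
* the largest of these amounts at the end, in percent of the substrate charged, epsilon
* the largest of these amounts at the end, in percent of the substrate charged, gamma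
* the largest of these amounts at the end, in percent of the substrate charged, alpha

In the green run the substrate stands near 30.3% with 0.70 equiv of partner, the limiting reagent, so about 69.7% can be converted in these flasks. Call target, isomer of the product and intermediate together the pool, and call side product gained per minute over the pool standing the drain. My reckoning takes it from the late teal readings at 85 °C, which give 0.112 min⁻¹, and from the last two green readings at 55 °C, which give a rougher 0.0179 min⁻¹. A straight line of its logarithm against inverse temperature has a slope worth 59.8 kJ mol⁻¹, which puts the drain at 0.0248 min⁻¹ for epsilon and 0.415 min⁻¹ for alpha. The fraction left after a time is the exponential of minus drain times time. Teal's first reading also shows 11.8% of the converted substrate already lost as side product, so the pool starts near 61.5%.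

For a lower bound, let the pool drain the whole 4.0 min. For an upper bound, let it drain over the second half, since amber's substrate at 2.00 min is within 1.6 percentage points of its reading at 4.00 min, and these flasks are hotter. The pool lies between 55.7% and 58.5% for epsilon, 39.3% and 49.1% for gamma, and 11.7% and 26.8% for alpha. Alpha's side product is then at least 42.9%, so I name it the leader there.

The forecast names target in each flask, at 44.5%, 49.5% and 47%, with the words “Isomer drains to side product, and target may be lost slightly” for gamma. Target can't exceed the pool, so gamma's figure stands just above its bracket and alpha's far above.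

    intermediate → side product (k = 0.00633 s⁻¹, Ea = 87.0 kJ mol⁻¹)
    intermediate ⇌ isomer of the product (K = 2.10, k = 0.0127 s⁻¹, Ea = 86.0 kJ mol⁻¹, ΔH = −17.0 kJ mol⁻¹)
    intermediate ⇌ target (K = 14.0, k = 0.0352 s⁻¹, Ea = 93.0 kJ mol⁻¹, ΔH = 27.0 kJ mol⁻¹)
    substrate + partner → intermediate + by-product (k = 57.4 M⁻¹ s⁻¹, Ea = 53.0 kJ mol⁻¹)
    (constants at 60 °C)

The flasks give target 44.7% in epsilon, target 39.0% in gamma and side product 56.8% in alpha, where target holds 12.7%. Alpha's pool of 13.2% sits at the bracket's foot. Alpha's side product owes its amount in part to two returns to intermediate, from target and from the isomer of the product, of which the return from target is the larger single effect: alpha's side product is 8.36% without the return from target and 23.6% without the return from the isomer of the product. At 100 °C, a flask like gamma has a drain of 0.251 min⁻¹ and a bracket from 22.5% to 37.2%, and its simulated pool is 24.8%.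

(The numbers in the tables come from a simulation with constants of no real substance; the scatter is artificial.)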